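**The problem**

13,14-Dihydro-PGE1 (21) is a cyclopentanone (ring C8–C12) with the saturated C1–C7 acid chain on C8, the ketone at C9, a hydroxyl on C11 and the saturated, C15-hydroxylated octyl chain on C12, configured 8R,11R,12R,15S. Only this one ring has to be closed, so the task is to join two unbranched chains to a five-membered ring with three contiguous stereocentres and to place a fourth, C15, four bonds from the ring. C15 is too remote to control the ring or be controlled by it, so it must come from the chiral pool or a reagent. C11 can direct C12 when the two are neighbours in the step that creates C12, and C12 then fixes C8, which is enolisable and settles trans to the C12 chain. The β-ketol (C9 ketone, C11 hydroxyl) is the fragile group: base, strong acid or an activated C11 oxygen expel the C11 substituent to give the cyclopentenone, so the acid, both carbinols and C8 must be unmasked near neutrality. The enabling feature is the saturated C13–C14 bond. In an open-chain precursor C12 is then an ordinary methylene five atoms from C8, and a carbenoid at C8 flanked by the C9 carbonyl can close C8–C12 by insertion into a C12–H bond, with no alkene present to be cyclopropanated. The cost is that this C–H bond lies next to the C11 oxygen, which lowers its reactivity and decides the C11/C12 relation.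

**Retrosynthesis**

21 ⇒ 20 ⇒ 19 (no skeletal bond cut). The C1 acid is carried as a methyl ester and the C15 hydroxyl as a TBDPS ether. Hydroxide would dehydrate the β-ketol, so the ester of 20 is to be cleaved by an esterase and the silyl ether of 19 by buffered HF. Both operations are standard for E-type prostaglandins.

19 ⇒ 17 (C11–O bond, made with inversion). The insertion planned below is expected to place the C11 silyloxy group cis to the C12 chain, while the target needs trans. Neither C11 epimer of the precursor can therefore give the 11R,12R ring directly. C11 is carried as its epimer, which sets C12 correctly, and is inverted afterwards. Because C12 cannot be epimerised, inverting C11 is the only workable correction. The forward reaction must be an SN2 displacement at a cyclopentyl carbinol β to a ketone without elimination.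

17 ⇒ 16 ⇒ 14 (C8–CO2Bn bond; C11–O–Si bond). The ester that stabilises the carbenoid and directs the C8 alkylation is removed by hydrogenolysis and decarboxylation. A benzyl ester is chosen because it can be cleaved beside the C1 methyl ester and the β-silyloxy ketone under neutral conditions. C11 carries TBS and C15 the more robust TBDPS, so the C11 hydroxyl can be freed alone for the inversion. The free C1 acid is avoided until the end because it would compete in the inversion step.

14 ⇒ 12 + 13 (C7–C8 bond). Alkylation of the cyclic β-keto ester 12 with methyl 7-bromoheptanoate 13 places the acid chain regiospecifically at C8. A plain cyclopentanone would alkylate at C8 and C10 and would eliminate.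

12 ⇒ 11 (C8–C12 bond, the key cut). Opening the ring here turns a trisubstituted cyclopentanone into a linear α-diazo β-keto ester whose two carbinol centres can be set one at a time. Cuts at C9–C10 or C10–C11 would need a branched precursor that already carries the C8/C12 relation. The forward reaction must select one methylene among many and relay C11 to C12.

11 ⇒ 10 ⇒ 9 (C8=N2; C11–O–Si). Diazo transfer to the active methylene and silylation of the aldol hydroxyl. Both are routine on δ-hydroxy β-keto esters.

9 ⇒ 4 + 7 (C10–C11 bond). A vinylogous aldol of the bis-silyl dienolate 7 of benzyl acetoacetate with aldehyde 4 delivers the whole C8–C11 unit and the C11 carbinol in one step. C15 is too far away to influence it, so a chiral catalyst must set C11. Diene 7 comes from benzyl acetoacetate 5 through enol ether 6.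

4 ⇒ 3 ⇒ 2 ⇒ 1 (C11 oxidation level; ring-opening of the lactone). (S)-δ-Decalactone 1 already holds C11–C20 and the C15 stereocentre. Opening to Weinreb amide 2, silylation to 3 and reduction give aldehyde 4.

**Roads not taken**

Alternative 1: The cut is the biosynthetic one: C8–C12, C9–O, C11–O and C15–O are all formed when cyclooxygenase doubly dioxygenates (8Z,11Z,14Z)-icosa-8,11,14-trienoic acid A1 to the endoperoxide prostaglandin H1 A2.
- Forward: isomerisation of A2 gives prostaglandin E1 A3, whose only C=C bond is C13=C14, so hydrogenation would give 21.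
- Merits: about three operations, no protecting groups, and all four stereocentres set by the enzyme. In step count and stereocontrol this road is better than the chosen plan.
- Weak points: the enzyme is a membrane haem protein that inactivates itself during turnover, A2 is a labile peroxide that also rearranges to other prostaglandin types, and the scale is small.
- Against it the chosen plan sets ordinary reagents and scale, freedom from biological supply and from a peroxide intermediate, and the chance to vary either chain.

Alternative 2: The cut is the C9–O bond of a bicyclic lactone. A flavin monooxygenase oxidises racemic cis-bicyclo[3.2.0]hept-2-en-6-one A4 enantiodivergently. The (1R,5S) enantiomer gives (1S,5R)-2-oxabicyclo[3.3.0]oct-6-en-3-one A5 by oxygen insertion next to the bridgehead, and the other enantiomer gives the regioisomeric lactone A6.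
- Merits: a cheap racemic ketone, high enantiopurity of both lactones, and a rigid cis-fused bicycle from which ring stereocentres are set by well-known lactone chemistry. For reliability of the ring stereochemistry this road is better than the chosen one.
- Weak points for this target: half of the material ends as A6. A5 still lacks the C11 oxygen, the C12 carbon branch and both chains. C9 arrives at the alcohol level, so a late protected oxidation is needed. The sequence is well over a dozen steps.
- Against it the chosen plan sets a shorter sequence, C9 at the ketone level from the start, and no discarded enantiomer. It accepts a selectivity risk in the insertion and an inversion at C11.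

Alternative 3: The cut is C8–C12 plus C9–C10 in a formal (3+2) union of succinaldehyde A7 with methyl (E)-9-nitronon-8-enoate A8. Enamine catalysis by a diarylprolinol silyl ether makes C8–C12 by Michael addition, and a base-induced Henry reaction closes C9–C10 to the cyclopentane A9.
- Merits: a catalytic, convergent step that sets C8 and C12 trans in one absolute sense, with the acid chain in place and a formyl handle for the lower chain. In step economy it is probably better than the chosen plan.
- Weak points for this target: the oxygen ends on C10 and the nitro group on C9, so the C9 ketone/C11 hydroxyl pattern has to be rebuilt through an elimination and re-oxygenation sequence via cyclopentenone-type intermediates. C15 must be set late by a reagent-controlled ketone reduction. The olefination-derived C13=C14 bond must be hydrogenated at a stage free of other reducible unsaturation.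
- Against it the chosen plan sets both carbinols from defined precursors before the ring exists and brings the saturated lower chain in directly. It pays with a C11 inversion.

Key step: step 9

**Remarks**

- Assumption: (S)-δ-decalactone of high enantiomeric purity is taken as purchasable.
- Assumption: the 1,2-induction of the insertion follows the known behaviour of 5-silyloxy-2-diazo-3-oxo esters, which give the 2,3-cis cyclopentanone; C11 is therefore carried as its epimer and inverted in step 13.
- Prostaglandin numbering (C1–C20) is used for atoms. TMS = trimethylsilyl, TBS = tert-butyldimethylsilyl, TBDPS = tert-butyldiphenylsilyl, DIAD = diisopropyl azodicarboxylate.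

**Route**

Step 1
Reactants: 1 (S)-δ-decalactone [(6S)-6-pentyloxan-2-one]
Product: 2 (5S)-5-hydroxy-N-methoxy-N-methyldecanamide
Conditions: MeNH(OMe)·HCl, AlMe3, CH2Cl2, 0 °C → rt; used without chromatography
Reagents that add atoms: N,O-dimethylhydroxylamine hydrochloride (CNOC.Cl)
Why: Aminolysis of a lactone by the aluminium amide (Weinreb amide formation) opens the ring without touching the C15 stereocentre; the amide later stops hydride reduction at the aldehyde.

Step 2
Reactants: 2 (5S)-5-hydroxy-N-methoxy-N-methyldecanamide
Product: 3 (5S)-5-(tert-butyldiphenylsilyloxy)-N-methoxy-N-methyldecanamide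
Conditions: TBDPSCl, imidazole, DMF, rt
Reagents that add atoms: tert-butyldiphenylsilyl chloride (CC(C)(C)[Si](Cl)(c1ccccc1)c1ccccc1)
Why: Silylation of the secondary alcohol traps the open form before it can relactonise; TBDPS is chosen so that it outlasts the C11 TBS ether in step 12.

Step 3
Reactants: 3 (5S)-5-(tert-butyldiphenylsilyloxy)-N-methoxy-N-methyldecanamide
Product: 4 (5S)-5-(tert-butyldiphenylsilyloxy)decanal
Conditions: DIBAL-H, THF, −78 °C; aq. Rochelle salt
Reagents that add atoms: none
Why: Hydride reduction of a Weinreb amide stops at the chelated hemiaminal and releases the aldehyde on work-up; the silyl ether and the stereocentre are not affected.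

Step 4
Reactants: 5 benzyl acetoacetate
Product: 6 benzyl 3-(trimethylsilyloxy)but-2-enoate (mixture of geometric isomers)
Conditions: TMSCl, Et3N, hexane, rt
Reagents that add atoms: chlorotrimethylsilane (C[Si](C)(C)Cl)
Why: O-Silylation of the enol of a β-keto ester, the usual first stage towards a 1,3-bis(silyloxy)diene.

Step 5
Reactants: 6 benzyl 3-(trimethylsilyloxy)but-2-enoate
Product: 7 1-(benzyloxy)-1,3-bis(trimethylsilyloxy)buta-1,3-diene
Conditions: LDA, THF, −78 °C; then TMSCl, −78 °C → rt; used crude
Reagents that add atoms: chlorotrimethylsilane (C[Si](C)(C)Cl)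
Why: Vinylogous (γ) deprotonation of the silyl enol ether and O-silylation of the resulting ester dienolate give the bis-silyl dienolate, which carries the nucleophilic terminus that becomes C10.

Step 6
Reactants: 4 (5S)-5-(tert-butyldiphenylsilyloxy)decanal; 7 1-(benzyloxy)-1,3-bis(trimethylsilyloxy)buta-1,3-diene
Product: 9 benzyl (5R,9S)-9-(tert-butyldiphenylsilyloxy)-5-hydroxy-3-oxotetradecanoate, via bis-trimethylsilyl aldol adduct 8 (not isolated)
Conditions: Ti(OiPr)4, (S)-BINOL (cat.), 4 Å molecular sieves, THF, −78 °C → rt; then TFA, THF–H2O, 0 °C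
Reagents that add atoms: none
Why: Vinylogous Mukaiyama aldol through the terminal carbon of the diene under a BINOL–titanium Lewis acid forms C10–C11. With (S)-BINOL the dienolate should add to the Si face of the aldehyde, the sense established for BINOL–titanium additions to aldehydes, giving the (5R) carbinol, which is the C11 epimer needed for step 9; the C15 centre is too remote to interfere. Acid work-up removes both TMS groups of 8.

Step 7
Reactants: 9 benzyl (5R,9S)-9-(tert-butyldiphenylsilyloxy)-5-hydroxy-3-oxotetradecanoate
Product: 10 benzyl (5R,9S)-5-(tert-butyldimethylsilyloxy)-9-(tert-butyldiphenylsilyloxy)-3-oxotetradecanoate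
Conditions: TBSCl, imidazole, DMF, 0 °C → rt
Reagents that add atoms: tert-butyldimethylsilyl chloride (CC(C)(C)[Si](C)(C)Cl)
Why: Silylation of the δ-hydroxyl; TBS is the kind of ether for which the insertion is known and it can be cleaved later in the presence of TBDPS.

Step 8
Reactants: 10 benzyl (5R,9S)-5-(tert-butyldimethylsilyloxy)-9-(tert-butyldiphenylsilyloxy)-3-oxotetradecanoate
Product: 11 benzyl (5R,9S)-2-diazo-5-(tert-butyldimethylsilyloxy)-9-(tert-butyldiphenylsilyloxy)-3-oxotetradecanoate
Conditions: 4-acetamidobenzenesulfonyl azide, Et3N, MeCN, 0 °C → rt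
Reagents that add atoms: 4-acetamidobenzenesulfonyl azide (CC(=O)Nc1ccc(cc1)S(=O)(=O)N=[N+]=[N-])
Why: Regitz diazo transfer to the active methylene; only C8 is acidic enough for Et3N, so the β-silyloxy ketone is not enolised towards C10.

Step 9
Reactants: 11 benzyl (5R,9S)-2-diazo-5-(tert-butyldimethylsilyloxy)-9-(tert-butyldiphenylsilyloxy)-3-oxotetradecanoate
Product: 12 benzyl (1R,2R,3S)-3-(tert-butyldimethylsilyloxy)-2-[(3S)-3-(tert-butyldiphenylsilyloxy)octyl]-5-oxocyclopentane-1-carboxylate
Conditions: Rh2(OAc)4 (1–2 mol %), CH2Cl2, reflux, slow addition of 11 at high dilution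
Reagents that add atoms: none
Why: Dirhodium tetraacetate decomposes the diazo group with loss of N2 to an electrophilic rhodium carbenoid at C8, flanked by the C9 ketone and the ester. The carbenoid inserts into a C12–H bond in a concerted, three-centre, hydride-transfer-like event with retention at C12, forming C8–C12. The closest known reaction type is the dirhodium tetracarboxylate-mediated 1,5 C–H insertion of α-diazo β-keto esters to 2-alkoxycarbonylcyclopentanones, including 5-silyloxy substrates. The ring C8–C9–C10–C11–C12 closes by 1,5 insertion through a chair-like six-centre transition state (C8, C9, C10, C11, C12 and the migrating H), preferred over four-membered closure at C11–H and six-membered closure at C13–H. C12 is controlled by C11: the chain on C12 sits pseudo-equatorial and the silyloxy group pseudo-axial, where the reacting C–H bond is gauche and not antiperiplanar to the C–O bond and so least depleted by it; this gives the 11,12-cis ring, so the (5R) centre of 11 leads to (2R,3S) in 12. C8 is formed as an enolisable centre that should settle trans to the C12 chain, and it is erased later. The step needs site selectivity for C12–H over the ether oxygen, C11–H and the ester side: the bulky, weakly basic silyl ether resists ylide formation, there is no alkene to cyclopropanate, the Z conformation of the benzyl ester keeps its C–H bonds and arene away from the carbenoid, and slow addition at high dilution suppresses dimerisation.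

Step 10
Reactants: 12 benzyl (1R,2R,3S)-3-(tert-butyldimethylsilyloxy)-2-[(3S)-3-(tert-butyldiphenylsilyloxy)octyl]-5-oxocyclopentane-1-carboxylate; 13 methyl 7-bromoheptanoate
Product: 14 benzyl (1S,2R,3S)-3-(tert-butyldimethylsilyloxy)-2-[(3S)-3-(tert-butyldiphenylsilyloxy)octyl]-1-(7-methoxy-7-oxoheptyl)-5-oxocyclopentane-1-carboxylate
Conditions: Cs2CO3, DMF, rt → 40 °C
Reagents that add atoms: none
Why: SN2 C-alkylation of the caesium enolate of a cyclic β-keto ester with a primary bromide forms C7–C8. The C8 enolate prevents enolisation towards C10, so the β-silyloxy group should not be expelled; attack anti to the C12 chain is expected, but the C8 configuration is erased in step 11.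

Step 11
Reactants: 14 benzyl (1S,2R,3S)-3-(tert-butyldimethylsilyloxy)-2-[(3S)-3-(tert-butyldiphenylsilyloxy)octyl]-1-(7-methoxy-7-oxoheptyl)-5-oxocyclopentane-1-carboxylate
Product: 16 methyl 7-[(1R,2R,3S)-3-(tert-butyldimethylsilyloxy)-2-[(3S)-3-(tert-butyldiphenylsilyloxy)octyl]-5-oxocyclopentyl]heptanoate, via beta-keto acid 15 (not isolated)
Conditions: H2 (1 atm), Pd/C, EtOAc, rt; filter; toluene, 60 °C; then KOAc, MeOH, rt
Reagents that add atoms: none
Why: Hydrogenolysis of the benzyl ester gives β-keto acid 15, which loses CO2 through a cyclic transition state on warming. Acetate-mediated enolisation then equilibrates C8 towards the more stable arrangement with the two chains trans (8R); the methyl ester and both silyl ethers are untouched.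

Step 12
Reactants: 16 methyl 7-[(1R,2R,3S)-3-(tert-butyldimethylsilyloxy)-2-[(3S)-3-(tert-butyldiphenylsilyloxy)octyl]-5-oxocyclopentyl]heptanoate
Product: 17 methyl 7-[(1R,2R,3S)-2-[(3S)-3-(tert-butyldiphenylsilyloxy)octyl]-3-hydroxy-5-oxocyclopentyl]heptanoate
Conditions: HF·pyridine, pyridine, THF, 0 °C → rt
Reagents that add atoms: none
Why: Buffered fluoride desilylation removes a secondary TBS ether much faster than a secondary TBDPS ether, and the buffered medium should spare the β-ketol.

Step 13
Reactants: 17 methyl 7-[(1R,2R,3S)-2-[(3S)-3-(tert-butyldiphenylsilyloxy)octyl]-3-hydroxy-5-oxocyclopentyl]heptanoate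
Product: 19 methyl 7-[(1R,2R,3R)-2-[(3S)-3-(tert-butyldiphenylsilyloxy)octyl]-3-hydroxy-5-oxocyclopentyl]heptanoate, via inverted formate 18 (not isolated)
Conditions: HCO2H, PPh3, DIAD, THF, 0 °C → rt; then MeOH, KHCO3 (cat.), 0 °C
Reagents that add atoms: formic acid (O=CO)
Why: Mitsunobu reaction: formate displaces the alkoxyphosphonium group by SN2 from the face opposite the C12 chain, which is the open face, and inverts C11 to the natural R configuration. The labile formate is then methanolysed under near-neutral conditions that should not trigger β-elimination.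

Step 14
Reactants: 19 methyl 7-[(1R,2R,3R)-2-[(3S)-3-(tert-butyldiphenylsilyloxy)octyl]-3-hydroxy-5-oxocyclopentyl]heptanoate
Product: 20 methyl 7-[(1R,2R,3R)-3-hydroxy-2-[(3S)-3-hydroxyoctyl]-5-oxocyclopentyl]heptanoate (13,14-dihydro-PGE1 methyl ester)
Conditions: HF·pyridine, MeCN, 0 °C → rt
Reagents that add atoms: none
Why: Fluoride-mediated cleavage of the C15 silyl ether under the buffered acidic conditions used for silyl ethers of E-type prostaglandins; no base is present to dehydrate the β-ketol.

Step 15
Reactants: 20 methyl 7-[(1R,2R,3R)-3-hydroxy-2-[(3S)-3-hydroxyoctyl]-5-oxocyclopentyl]heptanoate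
Product: 21 7-[(1R,2R,3R)-3-hydroxy-2-[(3S)-3-hydroxyoctyl]-5-oxocyclopentyl]heptanoic acid (13,14-dihydro-PGE1)
Conditions: porcine liver esterase, pH 8 phosphate buffer–acetone, 30 °C
Reagents that add atoms: water (O)
Why: Enzymatic ester hydrolysis near neutral pH, the standard way to free the C1 acid of an E-type prostaglandin without dehydration to the enone.

**Compound list**

1 | (S)-δ-decalactone [(6S)-6-pentyloxan-2-one] | CCCCC[C@H]1CCCC(=O)O1 | starting material
2 | (5S)-5-hydroxy-N-methoxy-N-methyldecanamide | CCCCC[C@H](O)CCCC(=O)N(C)OC | intermediate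
3 | (5S)-5-(tert-butyldiphenylsilyloxy)-N-methoxy-N-methyldecanamide | CCCCC[C@H](O[Si](c1ccccc1)(c1ccccc1)C(C)(C)C)CCCC(=O)N(C)OC | intermediate
4 | (5S)-5-(tert-butyldiphenylsilyloxy)decanal | CCCCC[C@H](O[Si](c1ccccc1)(c1ccccc1)C(C)(C)C)CCCC=O | intermediate
5 | benzyl acetoacetate | CC(=O)CC(=O)OCc1ccccc1 | starting material
6 | benzyl 3-(trimethylsilyloxy)but-2-enoate (mixture of geometric isomers) | CC(O[Si](C)(C)C)=CC(=O)OCc1ccccc1 | intermediate
7 | 1-(benzyloxy)-1,3-bis(trimethylsilyloxy)buta-1,3-diene | C=C(O[Si](C)(C)C)C=C(O[Si](C)(C)C)OCc1ccccc1 | intermediate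
8 | benzyl (5R,9S)-9-(tert-butyldiphenylsilyloxy)-3,5-bis(trimethylsilyloxy)tetradec-2-enoate | CCCCC[C@H](O[Si](c1ccccc1)(c1ccccc1)C(C)(C)C)CCC[C@@H](O[Si](C)(C)C)CC(O[Si](C)(C)C)=CC(=O)OCc1ccccc1 | intermediate
9 | benzyl (5R,9S)-9-(tert-butyldiphenylsilyloxy)-5-hydroxy-3-oxotetradecanoate | CCCCC[C@H](O[Si](c1ccccc1)(c1ccccc1)C(C)(C)C)CCC[C@@H](O)CC(=O)CC(=O)OCc1ccccc1 | intermediate
10 | benzyl (5R,9S)-5-(tert-butyldimethylsilyloxy)-9-(tert-butyldiphenylsilyloxy)-3-oxotetradecanoate | CCCCC[C@H](O[Si](c1ccccc1)(c1ccccc1)C(C)(C)C)CCC[C@@H](O[Si](C)(C)C(C)(C)C)CC(=O)CC(=O)OCc1ccccc1 | intermediate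
11 | benzyl (5R,9S)-2-diazo-5-(tert-butyldimethylsilyloxy)-9-(tert-butyldiphenylsilyloxy)-3-oxotetradecanoate | CCCCC[C@H](O[Si](c1ccccc1)(c1ccccc1)C(C)(C)C)CCC[C@@H](O[Si](C)(C)C(C)(C)C)CC(=O)C(=[N+]=[N-])C(=O)OCc1ccccc1 | intermediate
12 | benzyl (1R,2R,3S)-3-(tert-butyldimethylsilyloxy)-2-[(3S)-3-(tert-butyldiphenylsilyloxy)octyl]-5-oxocyclopentane-1-carboxylate | CCCCC[C@H](O[Si](c1ccccc1)(c1ccccc1)C(C)(C)C)CC[C@H]1[C@@H](O[Si](C)(C)C(C)(C)C)CC(=O)[C@@H]1C(=O)OCc2ccccc2 | intermediate
13 | methyl 7-bromoheptanoate | COC(=O)CCCCCCBr | starting material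
14 | benzyl (1S,2R,3S)-3-(tert-butyldimethylsilyloxy)-2-[(3S)-3-(tert-butyldiphenylsilyloxy)octyl]-1-(7-methoxy-7-oxoheptyl)-5-oxocyclopentane-1-carboxylate | CCCCC[C@H](O[Si](c1ccccc1)(c1ccccc1)C(C)(C)C)CC[C@H]1[C@@H](O[Si](C)(C)C(C)(C)C)CC(=O)[C@]1(C(=O)OCc2ccccc2)CCCCCCC(=O)OC | intermediate
15 | (1S,2R,3S)-3-(tert-butyldimethylsilyloxy)-2-[(3S)-3-(tert-butyldiphenylsilyloxy)octyl]-1-(7-methoxy-7-oxoheptyl)-5-oxocyclopentane-1-carboxylic acid | CCCCC[C@H](O[Si](c1ccccc1)(c1ccccc1)C(C)(C)C)CC[C@H]1[C@@H](O[Si](C)(C)C(C)(C)C)CC(=O)[C@]1(C(=O)O)CCCCCCC(=O)OC | intermediate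
16 | methyl 7-[(1R,2R,3S)-3-(tert-butyldimethylsilyloxy)-2-[(3S)-3-(tert-butyldiphenylsilyloxy)octyl]-5-oxocyclopentyl]heptanoate | CCCCC[C@H](O[Si](c1ccccc1)(c1ccccc1)C(C)(C)C)CC[C@H]1[C@@H](O[Si](C)(C)C(C)(C)C)CC(=O)[C@@H]1CCCCCCC(=O)OC | intermediate
17 | methyl 7-[(1R,2R,3S)-2-[(3S)-3-(tert-butyldiphenylsilyloxy)octyl]-3-hydroxy-5-oxocyclopentyl]heptanoate | CCCCC[C@H](O[Si](c1ccccc1)(c1ccccc1)C(C)(C)C)CC[C@H]1[C@@H](O)CC(=O)[C@@H]1CCCCCCC(=O)OC | intermediate
18 | methyl 7-[(1R,2R,3R)-2-[(3S)-3-(tert-butyldiphenylsilyloxy)octyl]-3-(formyloxy)-5-oxocyclopentyl]heptanoate | CCCCC[C@H](O[Si](c1ccccc1)(c1ccccc1)C(C)(C)C)CC[C@H]1[C@H](OC=O)CC(=O)[C@@H]1CCCCCCC(=O)OC | intermediate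
19 | methyl 7-[(1R,2R,3R)-2-[(3S)-3-(tert-butyldiphenylsilyloxy)octyl]-3-hydroxy-5-oxocyclopentyl]heptanoate | CCCCC[C@H](O[Si](c1ccccc1)(c1ccccc1)C(C)(C)C)CC[C@H]1[C@H](O)CC(=O)[C@@H]1CCCCCCC(=O)OC | intermediate
20 | methyl 7-[(1R,2R,3R)-3-hydroxy-2-[(3S)-3-hydroxyoctyl]-5-oxocyclopentyl]heptanoate | CCCCC[C@H](O)CC[C@H]1[C@H](O)CC(=O)[C@@H]1CCCCCCC(=O)OC | intermediate
21 | 7-[(1R,2R,3R)-3-hydroxy-2-[(3S)-3-hydroxyoctyl]-5-oxocyclopentyl]heptanoic acid (13,14-dihydro-PGE1) | CCCCC[C@H](O)CC[C@H]1[C@H](O)CC(=O)[C@@H]1CCCCCCC(=O)O | target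

**Step count and risks**

Total step count: 15. Longest linear sequence: 13 steps (steps 1–3 and 6–15, from lactone 1); steps 4–5 form the side branch to diene 7.

Step 9 (key step). The insertion may lose site control or stereocontrol. Because the C12–H bond is inductively depleted by the C11 oxygen, the carbenoid may be captured by the ether oxygen (ylide formation and silyl transfer), insert into the activated C11–H bond, or dimerise. The pseudo-axial preference of the silyloxy group, on which the cis relation rests, may also be weaker or reversed in this long-chain benzyl ester. A change of dirhodium carboxylate would be tried first. The fallback reverses the stereochemical relay and applies if the induction is found to favour the trans ring.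
- It sets out from aldehyde 4. Step 6 is run with (R)-BINOL to give the C11-epimeric aldol benzyl (5S,9S)-9-(tert-butyldiphenylsilyloxy)-5-hydroxy-3-oxotetradecanoate F1.
- Silylation as in step 7 gives the TBS ether F2, and diazo transfer as in step 8 gives the diazo ester F3.
- Insertion then gives the 11,12-trans cyclopentanone F4 with the natural C11 and C12 configurations.
- Alkylation with 13 as in step 10 gives the quaternary keto diester F5, and hydrogenolysis with decarboxylation as in step 11 gives the bis-silyl ether F6.
- Selective removal of the TBS group under the conditions of step 12 comes back to the route at 19, so the inversion of step 13 is no longer needed.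

Step 13. Elimination may win over substitution. The activated C11 oxygen lies β to the ketone with acidic C10–H bonds, so loss of the phosphonium oxide to give the cyclopentenone competes with SN2 attack. The fallback makes the elimination deliberate and restores the oxygen by conjugate addition.
- From 17, MsCl and Et3N in CH2Cl2 give the enone methyl 7-[(1R,2S)-2-[(3S)-3-(tert-butyldiphenylsilyloxy)octyl]-5-oxocyclopent-3-en-1-yl]heptanoate F7.
- CuCl, NaOtBu and a bisphosphine catalyse conjugate addition of B2pin2 in THF–MeOH; boron should add trans to the C12 chain to give the β-boryl ketone F8.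
- Oxidation with NaBO3 in THF–H2O replaces boron by hydroxyl with retention and comes back at 19.

Step 10. C-Alkylation at the hindered tertiary enolate carbon may be slow, which would open the way to O-alkylation and, on prolonged exposure to carbonate, to expulsion of the C11 silanolate. The fallback installs the chain under neutral conditions in two stages.
- From 12, Tsuji–Trost allylation with allyl methyl carbonate and Pd(PPh3)4 in THF gives the C8-allyl keto ester F9.
- Cross-metathesis with methyl hex-5-enoate and second-generation Grubbs catalyst in CH2Cl2 gives the unsaturated diester F10.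
- The conditions of step 11 then saturate the C5=C6 bond along with the hydrogenolysis and decarboxylation and come back at 16.

Step 6. Facial selectivity in the aldol of an unbranched aliphatic aldehyde with the benzyl ester diene may be insufficient. Because C15 is already fixed, any shortfall appears as the C11 epimer, which is hard to remove later and would feed the wrong C12 configuration into step 9. The fallback sets C11 by a stoichiometric reagent.
- From 4, Brown allylation with (−)-Ipc2B(allyl), made from (−)-Ipc2BOMe and allylmagnesium bromide and expected to add to the Si face, gives the homoallylic alcohol (4R,8S)-8-(tert-butyldiphenylsilyloxy)tridec-1-en-4-ol F11 after oxidative work-up.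
- TBSOTf and 2,6-lutidine give the TBS ether F12.
- Ozonolysis with PPh3 work-up gives the aldehyde (3R,7S)-3-(tert-butyldimethylsilyloxy)-7-(tert-butyldiphenylsilyloxy)dodecanal F13.
- Roskamp homologation with benzyl diazoacetate and SnCl2 in CH2Cl2 comes back at 10.

**Further compounds**

F1 | step 9 | benzyl (5S,9S)-9-(tert-butyldiphenylsilyloxy)-5-hydroxy-3-oxotetradecanoate | CCCCC[C@H](O[Si](c1ccccc1)(c1ccccc1)C(C)(C)C)CCC[C@H](O)CC(=O)CC(=O)OCc1ccccc1
F2 | step 9 | benzyl (5S,9S)-5-(tert-butyldimethylsilyloxy)-9-(tert-butyldiphenylsilyloxy)-3-oxotetradecanoate | CCCCC[C@H](O[Si](c1ccccc1)(c1ccccc1)C(C)(C)C)CCC[C@H](O[Si](C)(C)C(C)(C)C)CC(=O)CC(=O)OCc1ccccc1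
F3 | step 9 | benzyl (5S,9S)-2-diazo-5-(tert-butyldimethylsilyloxy)-9-(tert-butyldiphenylsilyloxy)-3-oxotetradecanoate | CCCCC[C@H](O[Si](c1ccccc1)(c1ccccc1)C(C)(C)C)CCC[C@H](O[Si](C)(C)C(C)(C)C)CC(=O)C(=[N+]=[N-])C(=O)OCc1ccccc1
F4 | step 9 | benzyl (1R,2R,3R)-3-(tert-butyldimethylsilyloxy)-2-[(3S)-3-(tert-butyldiphenylsilyloxy)octyl]-5-oxocyclopentane-1-carboxylate | CCCCC[C@H](O[Si](c1ccccc1)(c1ccccc1)C(C)(C)C)CC[C@H]1[C@H](O[Si](C)(C)C(C)(C)C)CC(=O)[C@@H]1C(=O)OCc2ccccc2
F5 | step 9 | benzyl (1S,2R,3R)-3-(tert-butyldimethylsilyloxy)-2-[(3S)-3-(tert-butyldiphenylsilyloxy)octyl]-1-(7-methoxy-7-oxoheptyl)-5-oxocyclopentane-1-carboxylate | CCCCC[C@H](O[Si](c1ccccc1)(c1ccccc1)C(C)(C)C)CC[C@H]1[C@H](O[Si](C)(C)C(C)(C)C)CC(=O)[C@]1(C(=O)OCc2ccccc2)CCCCCCC(=O)OC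
F6 | step 9 | methyl 7-[(1R,2R,3R)-3-(tert-butyldimethylsilyloxy)-2-[(3S)-3-(tert-butyldiphenylsilyloxy)octyl]-5-oxocyclopentyl]heptanoate | CCCCC[C@H](O[Si](c1ccccc1)(c1ccccc1)C(C)(C)C)CC[C@H]1[C@H](O[Si](C)(C)C(C)(C)C)CC(=O)[C@@H]1CCCCCCC(=O)OC
F7 | step 13 | methyl 7-[(1R,2S)-2-[(3S)-3-(tert-butyldiphenylsilyloxy)octyl]-5-oxocyclopent-3-en-1-yl]heptanoate | CCCCC[C@H](O[Si](c1ccccc1)(c1ccccc1)C(C)(C)C)CC[C@H]1C=CC(=O)[C@@H]1CCCCCCC(=O)OC
F8 | step 13 | methyl 7-[(1R,2S,3R)-2-[(3S)-3-(tert-butyldiphenylsilyloxy)octyl]-5-oxo-3-(4,4,5,5-tetramethyl-1,3,2-dioxaborolan-2-yl)cyclopentyl]heptanoate | CCCCC[C@H](O[Si](c1ccccc1)(c1ccccc1)C(C)(C)C)CC[C@H]1[C@H](B2OC(C)(C)C(C)(C)O2)CC(=O)[C@@H]1CCCCCCC(=O)OC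
F9 | step 10 | benzyl (1S,2R,3S)-3-(tert-butyldimethylsilyloxy)-2-[(3S)-3-(tert-butyldiphenylsilyloxy)octyl]-5-oxo-1-(prop-2-en-1-yl)cyclopentane-1-carboxylate | CCCCC[C@H](O[Si](c1ccccc1)(c1ccccc1)C(C)(C)C)CC[C@H]1[C@@H](O[Si](C)(C)C(C)(C)C)CC(=O)[C@]1(C(=O)OCc2ccccc2)CC=C
F10 | step 10 | benzyl (1S,2R,3S)-3-(tert-butyldimethylsilyloxy)-2-[(3S)-3-(tert-butyldiphenylsilyloxy)octyl]-1-[(2E)-7-methoxy-7-oxohept-2-en-1-yl]-5-oxocyclopentane-1-carboxylate | CCCCC[C@H](O[Si](c1ccccc1)(c1ccccc1)C(C)(C)C)CC[C@H]1[C@@H](O[Si](C)(C)C(C)(C)C)CC(=O)[C@]1(C(=O)OCc2ccccc2)C/C=C/CCCC(=O)OC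
F11 | step 6 | (4R,8S)-8-(tert-butyldiphenylsilyloxy)tridec-1-en-4-ol | CCCCC[C@H](O[Si](c1ccccc1)(c1ccccc1)C(C)(C)C)CCC[C@@H](O)CC=C
F12 | step 6 | (4R,8S)-4-(tert-butyldimethylsilyloxy)-8-(tert-butyldiphenylsilyloxy)tridec-1-ene | CCCCC[C@H](O[Si](c1ccccc1)(c1ccccc1)C(C)(C)C)CCC[C@@H](O[Si](C)(C)C(C)(C)C)CC=C
F13 | step 6 | (3R,7S)-3-(tert-butyldimethylsilyloxy)-7-(tert-butyldiphenylsilyloxy)dodecanal | CCCCC[C@H](O[Si](c1ccccc1)(c1ccccc1)C(C)(C)C)CCC[C@@H](O[Si](C)(C)C(C)(C)C)CC=O
A1 | alternative 1 | (8Z,11Z,14Z)-icosa-8,11,14-trienoic acid | CCCCC/C=C\C/C=C\C/C=C\CCCCCCC(=O)O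
A2 | alternative 1 | prostaglandin H1 | CCCCC[C@H](O)/C=C/[C@H]1[C@H]2C[C@H](OO2)[C@@H]1CCCCCCC(=O)O
A3 | alternative 1 | prostaglandin E1 | CCCCC[C@H](O)/C=C/[C@H]1[C@H](O)CC(=O)[C@@H]1CCCCCCC(=O)O
A4 | alternative 2 | racemic cis-bicyclo[3.2.0]hept-2-en-6-one | O=C1CC2C=CCC12
A5 | alternative 2 | (1S,5R)-2-oxabicyclo[3.3.0]oct-6-en-3-one | O=C1C[C@@H]2C=CC[C@@H]2O1
A6 | alternative 2 | (1R,5S)-3-oxabicyclo[3.3.0]oct-6-en-2-one | O=C1OC[C@H]2C=CC[C@@H]12
A7 | alternative 3 | succinaldehyde | O=CCCC=O
A8 | alternative 3 | methyl (E)-9-nitronon-8-enoate | COC(=O)CCCCCC/C=C/[N+](=O)[O-]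
A9 | alternative 3 | methyl 7-(2-formyl-4-hydroxy-5-nitrocyclopentyl)heptanoate (C8 and C12 trans, C9 and C10 as mixtures) | O=C[C@H]1CC(O)C([N+](=O)[O-])[C@@H]1CCCCCCC(=O)OC
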